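## Retrosynthetic overview

1. The target is the all-trans 2,5-diaryl-3,4-bis(hydroxymethyl)tetrahydrofuran. The THF ring is formed last by SN1 closure of the C2–O bond: a benzylic cation on the syringyl side is trapped by the oxygen on the trimethoxyphenyl-bearing carbon, with both primary alcohols masked as acetates.
2. The acyclic precursor comes from reduction of a trans-α,β-disubstituted γ-butyrolactone. The lactone is a temporary ring whose trans-selective enolate aldol with O-silyl syringaldehyde sets the C3/C4 trans relationship.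
3. The β-substituted lactone comes from an Evans syn-aldol of a succinate-derived N-acyloxazolidinone with 3,4,5-trimethoxybenzaldehyde (sets C5 and C4), then silylation and reductive auxiliary removal with lactonisation.
4. Ring order: γ-lactone (Step 4) → opened (Step 7) → tetrahydrofuran (Step 9).

Assumption: the syringyl carbinol centre in 10–12 is an epimer mixture (drawn undefined); it is ionised and reset in Step 9. Compounds 1, 2, 4 and 8 are taken as commercial. THF numbering used below: C2 bears the syringyl ring, C5 the trimethoxyphenyl ring.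

## Route

**Step 1**
Reactants: 1, (R)-4-benzyl-1,3-oxazolidin-2-one; 2, methyl 4-chloro-4-oxobutanoate
Product: 3, methyl 4-[(4R)-4-benzyl-2-oxo-1,3-oxazolidin-3-yl]-4-oxobutanoate
Conditions: n-BuLi, THF, −78 °C; then 2, −78 → 0 °C
Reagents that add atoms: none
Why: N-acylation of the lithiated oxazolidinone by the acid chloride (Evans imide formation); no new stereocentre.

**Step 2**
Reactants: 3; 4, 3,4,5-trimethoxybenzaldehyde
Product: 5, methyl (3R,4R)-3-{[(4R)-4-benzyl-2-oxo-1,3-oxazolidin-3-yl]carbonyl}-4-hydroxy-4-(3,4,5-trimethoxyphenyl)butanoate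
Conditions: Bu2BOTf, i-Pr2NEt, CH2Cl2, −78 → 0 °C; 4, −78 → 0 °C; pH 7 buffer, MeOH, H2O2, 0 °C; crude used directly
Reagents that add atoms: none
Why: Evans boron syn-aldol; the Z-enolate reacts through a Zimmerman–Traxler transition state and the (R)-auxiliary fixes both new centres as (3R,4R), which become C4 and C5 of the THF.

**Step 3**
Reactants: 5
Product: 6, methyl (3R,4R)-3-{[(4R)-4-benzyl-2-oxo-1,3-oxazolidin-3-yl]carbonyl}-4-[(tert-butyldimethylsilyl)oxy]-4-(3,4,5-trimethoxyphenyl)butanoate
Conditions: TBSOTf, 2,6-lutidine, CH2Cl2, −78 → 0 °C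
Reagents that add atoms: TBSOTf, CC(C)(C)[Si](C)(C)OS(=O)(=O)C(F)(F)F
Why: O-silylation of the aldol hydroxyl stops it lactonising onto the methyl ester, so only the primary alcohol made in Step 4 can close the lactone.

**Step 4**
Reactants: 6
Product: 7, (4S)-4-[(R)-[(tert-butyldimethylsilyl)oxy](3,4,5-trimethoxyphenyl)methyl]oxolan-2-one (auxiliary 1 recovered)
Conditions: NaBH4, THF–H2O, 0 °C → rt; then cat. PPTS, CH2Cl2, rt
Reagents that add atoms: none
Why: chemoselective reductive cleavage of the N-acyloxazolidinone to the primary alcohol, which lactonises (5-exo) onto the untouched methyl ester; no stereocentre is touched.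

**Step 5**
Reactants: 8, syringaldehyde (4-hydroxy-3,5-dimethoxybenzaldehyde)
Product: 9, 4-[(tert-butyldimethylsilyl)oxy]-3,5-dimethoxybenzaldehyde
Conditions: TBSCl, imidazole, DMF, rt
Reagents that add atoms: TBSCl, CC(C)(C)[Si](C)(C)Cl
Why: phenol silylation; the silyl ether survives the enolate and hydride steps and keeps the ring electron-rich for Step 9.

**Step 6**
Reactants: 7; 9
Product: 10, (3R,4S)-3-{hydroxy[4-(tert-butyldimethylsilyloxy)-3,5-dimethoxyphenyl]methyl}-4-[(R)-[(tert-butyldimethylsilyl)oxy](3,4,5-trimethoxyphenyl)methyl]oxolan-2-one (carbinol epimers)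
Conditions: LDA, THF, −78 °C; then 9, −78 °C; AcOH quench at −78 °C
Reagents that add atoms: none
Why: lactone lithium-enolate aldol; the aldehyde adds anti to the bulky C4 substituent, giving the 3,4-trans lactone and so the correct C3 configuration of the THF.

**Step 7**
Reactants: 10
Product: 11, (2S,3S)-2-[(R)-[(tert-butyldimethylsilyl)oxy](3,4,5-trimethoxyphenyl)methyl]-3-{hydroxy[4-(tert-butyldimethylsilyloxy)-3,5-dimethoxyphenyl]methyl}butane-1,4-diol
Conditions: LiBH4, THF (cat. MeOH), 0 °C → rt
Reagents that add atoms: none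
Why: hydride reduction of the lactone to the 1,4-diol; alkyl and aryl silyl ethers are stable to LiBH4 and no stereocentre changes.

**Step 8**
Reactants: 11
Product: 12, the triacetate of 11 (two primary acetates and the syringyl benzylic acetate)
Conditions: Ac2O, pyridine, cat. DMAP, CH2Cl2, 0 °C → rt
Reagents that add atoms: acetic anhydride, CC(=O)OC(C)=O
Why: exhaustive acylation blocks both primary oxygens (which would otherwise give furofuran-type ethers) and turns the syringyl carbinol into the only good benzylic leaving group.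

**Step 9**
Reactants: 12
Product: 13, [(2R,3S,4S,5R)-2-[4-(tert-butyldimethylsilyloxy)-3,5-dimethoxyphenyl]-5-(3,4,5-trimethoxyphenyl)oxolane-3,4-diyl]bis(methylene) diacetate
Conditions: BF3·OEt2, CH2Cl2, −78 → −20 °C; aq. NaHCO3
Reagents that add atoms: none
Why: SN1 cycloetherification: the Lewis acid ionises the electron-rich benzylic acetate and the silyl ether oxygen closes the ring 5-exo with loss of the silyl group. C5 is retained, and the new C2 centre forms trans to the C3 substituent, the all-trans isomer being both the kinetic and (by reversible ionisation) thermodynamic product.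

**Step 10**
Reactants: 13
Product: 14, [(2R,3S,4S,5R)-2-(4-hydroxy-3,5-dimethoxyphenyl)-5-(3,4,5-trimethoxyphenyl)oxolane-3,4-diyl]dimethanol (target)
Conditions: K2CO3, MeOH, rt → 40 °C
Reagents that add atoms: none
Why: base methanolysis removes both acetates and the phenolic silyl ether in one operation; no acid is present, so the benzylic ether centres are not disturbed.

## Compound list

1 | (R)-4-benzyl-1,3-oxazolidin-2-one | O=C1N[C@H](Cc2ccccc2)CO1 | starting material
2 | methyl 4-chloro-4-oxobutanoate | COC(=O)CCC(Cl)=O | starting material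
3 | methyl 4-[(4R)-4-benzyl-2-oxo-oxazolidin-3-yl]-4-oxobutanoate | COC(=O)CCC(=O)N1C(=O)OC[C@H]1Cc1ccccc1 | intermediate
4 | 3,4,5-trimethoxybenzaldehyde | COc1cc(C=O)cc(OC)c1OC | starting material
5 | (3R,4R) syn-aldol adduct | COC(=O)C[C@H]([C@@H](O)c1cc(OC)c(OC)c(OC)c1)C(=O)N1C(=O)OC[C@H]1Cc1ccccc1 | intermediate
6 | TBS ether of 5 | COC(=O)C[C@H]([C@@H](O[Si](C)(C)C(C)(C)C)c1cc(OC)c(OC)c(OC)c1)C(=O)N1C(=O)OC[C@H]1Cc1ccccc1 | intermediate
7 | (4S)-4-[(R)-TBSO(3,4,5-trimethoxyphenyl)methyl]oxolan-2-one | O=C1C[C@@H](CO1)[C@@H](O[Si](C)(C)C(C)(C)C)c1cc(OC)c(OC)c(OC)c1 | intermediate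
8 | syringaldehyde | COc1cc(C=O)cc(OC)c1O | starting material
9 | 4-(tert-butyldimethylsilyloxy)-3,5-dimethoxybenzaldehyde | COc1cc(C=O)cc(OC)c1O[Si](C)(C)C(C)(C)C | intermediate
10 | (3R,4S)-trans aldol lactone (carbinol epimers) | O=C1OC[C@@H]([C@@H](O[Si](C)(C)C(C)(C)C)c2cc(OC)c(OC)c(OC)c2)[C@@H]1C(O)c1cc(OC)c(O[Si](C)(C)C(C)(C)C)c(OC)c1 | intermediate
11 | (2S,3S)-triol | OC[C@@H]([C@@H](O[Si](C)(C)C(C)(C)C)c1cc(OC)c(OC)c(OC)c1)[C@@H](CO)C(O)c1cc(OC)c(O[Si](C)(C)C(C)(C)C)c(OC)c1 | intermediate
12 | triacetate of 11 | CC(=O)OC[C@@H]([C@@H](O[Si](C)(C)C(C)(C)C)c1cc(OC)c(OC)c(OC)c1)[C@@H](COC(C)=O)C(OC(C)=O)c1cc(OC)c(O[Si](C)(C)C(C)(C)C)c(OC)c1 | intermediate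
13 | (2R,3S,4S,5R)-THF diacetate aryl silyl ether | COc1cc([C@@H]2O[C@@H](c3cc(OC)c(OC)c(OC)c3)[C@H](COC(C)=O)[C@H]2COC(C)=O)cc(OC)c1O[Si](C)(C)C(C)(C)C | intermediate
14 | [(2R,3S,4S,5R)-2-(4-hydroxy-3,5-dimethoxyphenyl)-5-(3,4,5-trimethoxyphenyl)oxolane-3,4-diyl]dimethanol | COc1cc([C@@H]2O[C@@H](c3cc(OC)c(OC)c(OC)c3)[C@H](CO)[C@H]2CO)cc(OC)c1O | target

## Summary

Total steps: 10. Longest linear sequence: 9 (Steps 1–4, 6–10); Step 5 is a one-step side branch.

Steps most likely to fail:

1. **Steps 2–3 (aldol, then silylation).** The γ-hydroxy methyl ester 5 may lactonise to the trans-paraconyl imide before it is silylated, which would lead to the wrong lactone. Fallback: drop the ester from the aldol partner. Run the Evans syn-aldol on (R)-4-benzyl-3-(pent-4-enoyl)oxazolidin-2-one with 4, silylate, reduce with LiBH4 to the primary alcohol, then ozonolyse the alkene and oxidise the resulting lactol to the same lactone 7.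

2. **Step 9 (cationic ring closure).** Competing Friedel–Crafts closure onto the trimethoxyphenyl ring (aryltetralin), E1 elimination, acetate participation, or sluggish attack by the silyl ether. Fallback: switch to a quinone-methide etherification with a free hydroxyl. From 11, selectively pivaloylate the two primary alcohols, remove both silyl groups (TBAF/AcOH) to give the free-phenol 1,4-diol, close with cat. PPTS/CSA under thermodynamic control, then cleave the pivalates.

3. **Step 6 (lactone aldol).** Retro-aldol on work-up or incomplete trans selectivity. Fallback: replace the aldol by C-acylation of the enolate of 7 with an activated 4-TBSO-3,5-dimethoxybenzoic acid derivative. The α-aroyl lactone equilibrates to trans, and LiBH4 then reduces ketone and lactone together to the same triol 11.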